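Take the hour as the unit and count turnovers: divide the product made by the catalyst charged and by the time.

| setting | maple | oak | larch | alder | summer | spring | noon | dawn |
|---|---|---|---|---|---|---|---|---|
| starting material | 0.10 M | 0.10 M | 0.10 M | 0.10 M | 0.025 M | 0.10 M | 0.10 M | 0.20 M |
| coupling partner | 0.050 M (fed, over 25 min) | 0.050 M (fed, over 25 min) | 0.050 M (fed, over 25 min) | 0.027 M (fed, over 25 min) | 0.0250 M (fed, over 100 min) | 0.0500 M (fed, over 25 min) | 0.0120 M (fed, over 40 min) | 0.0500 M (fed, over 40 min) |
| free catalyst | 0.12 mM | 0.16 mM | 0.22 mM | 0.20 mM | 0.20 mM | 0.20 mM | 0.20 mM | 0.12 mM |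
| remark | run made earlier | run made earlier | run made earlier | run made earlier |  |  |  |  |
| time |  |  |  |  | 5.0 h | 5.0 h | 5.0 h | 5.0 h |

| run | time / h | product / % | starting material / % |
|---|---|---|---|
| maple | 0.667 | 5 | 97 |
| maple | 1.33 | 11 | 92 |
| maple | 2.00 | 11 | 89 |
| maple | 3.00 | 18 | 79 |
| maple | 4.00 | 27 | 75 |
| oak | 0.667 | 7 | 94 |
| oak | 1.33 | 11 | 90 |
| oak | 2.00 | 17 | 82 |
| oak | 3.00 | 25 | 76 |
| oak | 4.00 | 38 | 66 |
| larch | 0.667 | 9 | 89 |
| larch | 1.33 | 18 | 85 |
| larch | 2.00 | 27 | 76 |
| larch | 3.00 | 35 | 66 |
| larch | 4.00 | 43 | 57 |
| alder | 0.333 | 3 | 95 |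
| alder | 0.833 | 8 | 87 |
| alder | 1.50 | 14 | 83 |
| alder | 2.50 | 24 | 75 |
| alder | 4.00 | 25 | 73 |

(scatter of a reading: 1.5 percentage points)



* the flasks put in order of amount of product, in percent of the starting material charged, best first, at 5.0 h (summer / spring / noon / dawn)
* the same order at 1.0 h (summer / spring / noon / dawn)
* the amount of product, in percent of the starting material charged of the flask you put first, at 5.0 h
* the amount of product, in percent of the starting material charged of the flask you put last, at 5.0 h

At their last readings, maple and oak together give 58.0 h⁻¹, the turnover rate: product formed per catalyst per hour. Take product at a given time as the smaller of two amounts, the charge of coupling partner and turnover rate × [free catalyst] × time. Call the common logarithm of the second amount over the first, at 5.0 h, the margin.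

Now ask which number has to be known well. Noon has a margin of 0.685, so an error in the turnover rate hardly touches it; coupling partner is its limiting reagent, and its charge gives 12.0%. Spring, at 0.0647, stands on the edge, so expect a little under 50.0%. Dawn, at −0.157, follows the turnover rate one for one and gives 17.4%.

Summer's margin of 0.366 looks safe. But the turnover rate was read with [starting material] no lower than oak's final 0.0660 M, and summer starts 0.422 below that in logarithm, a gap wider than its margin. So the pull of [starting material] on the turnover rate is the number that matters, and the readings do not give it. Commit to 100% for summer, as the weakest figure here, and to the order summer, spring, dawn, noon. At 1.0 h the same rule gives summer 46.4%, spring 11.6%, noon 11.6%, a tie with spring that the rule does not break, and dawn 3.48%.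

The forecast, holding the rate “independent of starting material”, gave summer > spring > dawn > noon at 5.0 h and summer > spring > noon > dawn at 1.0 h, with 95% for summer and 12% for noon.

The simulation gives summer > spring > dawn > noon at 5.0 h and summer > spring > noon > dawn at 1.0 h, with summer at 77.3% and noon at 11.6%.

    coupling partner + free catalyst ⇌ catalyst intermediate A (K = 69.0 M⁻¹, k = 52800 M⁻¹ h⁻¹)
    catalyst intermediate A → catalyst intermediate B (k = 2170 h⁻¹)
    starting material + catalyst intermediate B ⇌ catalyst intermediate C (K = 320 M⁻¹, k = 2310 M⁻¹ h⁻¹)
    catalyst intermediate C ⇌ catalyst intermediate D (K = 1.80, k = 188 h⁻¹)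
    catalyst intermediate D → free catalyst + product (k = 254 h⁻¹)
    product + catalyst intermediate B → spent catalyst (k = 0.139 M⁻¹ h⁻¹)
    coupling partner ⇌ dormant form (K = 47.0, k = 0.0749 h⁻¹)

Summer ends at 5.0 h with 10% of its coupling partner still unbound, and its catalyst averaged 19.3 h⁻¹, slower than the turnover rate of 58.0 h⁻¹. The time allowed is the largest single effect on that shortfall: left until 50.0 h, summer reaches 88.4%, a gain of 11 percentage points and 49% of what is missing. The neighbour of noon with 0.0072 M of coupling partner has a margin of 0.906, so its cap of 7.20% should hold, and it gives 7.05%.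

(All runs were computed for an exercise, noise included.)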